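## The problem

The target 13 is a 1,7-diarylheptanoid in which an oxygen bridges two chain carbons to form an oxane. In the locants used throughout, O1 is the ring oxygen, C2 carries the CH2CH2–ring B chain, C4 the hydroxyl, and C6 the guaiacyl ring A (systematic names in the compound lines use their own locants). There are three stereocentres, (2S,4S,6S): the two carbon substituents are cis and equatorial, and the C4 hydroxyl is axial, trans to both. The centres are not independent. C6 can set C2, because hydrogen adds to a C2=C3 double bond from the face away from the aryl group, and the locked diequatorial chair then directs a bulky hydride to give the axial C4 alcohol. Only one centre therefore needs outside control. The fragile parts are the two phenols, which must stay masked until the end, and the C6–O1 bond, a benzylic ether para to an oxygen donor that can ionise under acid and can be hydrogenolysed. β-Alkoxy ketone intermediates can also open by retro-oxa-Michael reaction. The enabling feature is that, at the 2,3-dihydro-4-pyranone oxidation level, C2–C3–C4–C5 is a four-carbon unit with a carbonyl at C4, nucleophilic at C5 (enolate) and electrophilic at C2 (oxocarbenium). Joining the two ends of this 1,4-dipole on paper gives a neutral, achiral, strained 3-ethoxycyclobutanone, and O1 with C6 is then the carbonyl group of O-benzylvanillin.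

## Retrosynthesis

**C4–H.** The axial alcohol of 13 is the less stable C4 epimer, so it cannot come from equilibration, and ring closures that install C4 oxygen under thermodynamic control would give the equatorial epimer. Cutting the C4–H bond leads to ketone 12, which has one stereocentre fewer and a chair locked by two equatorial groups. The forward step needs a hydride bulky enough to attack only from the equatorial side and tolerant of two phenoxides; LiBH(sec-Bu)3 in excess fits.

**C2–H, C3–H and the two O–benzyl bonds.** Removing the hydrogens across C2–C3 of 12 and restoring the benzyl ethers gives dihydropyranone 11, whose only stereocentre is C6. This cut is preferred to keeping C2 as a stereocentre and closing the ring by oxa-Michael addition, because one catalytic hydrogenation should saturate the double bond cis to C6–H and remove both benzyl groups. The forward step must reduce the enol ether double bond without breaking the C6–O1 bond.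

**C5–C6 and O1–C2 (key disconnection).** Cutting the vinylogous ester of 11 at these two bonds leaves O1 and C6 as aldehyde 8 and C2–C5 as the zwitterion 9, enolate at C5 and ethoxy-oxocarbenium ion at C2. Zwitterion 9 is the ring-opened isomer of cyclobutanone 7. In the forward direction 9 and 8 give the cyclic ketal 10, which loses its ethoxy group to give 11. The neighbouring cut (O1–C6 and C2–C3) would need an enolisable aliphatic aldehyde and a styryl diene, and a cut of O1–C2 alone only moves the stereochemical problem into an open-chain aldol. Here both partners are robust and achiral: 7 has a mirror plane, so its two ring CH2 groups are equivalent and only one dipole can form, and 8 has no α-hydrogens. The forward reaction asks a chiral Lewis acid to open the ring, to choose one face of the aldehyde, and to leave the benzylic ether of the product alone.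

**The four-membered ring.** Ketone 7 is the dechlorination product of 6, and 6 is opened at both ring bonds to the CCl2–C(=O) unit into dichloroketene 5 (made from trichloroacetyl chloride 4) and enol ether 3. Polarity fixes the regiochemistry: the nucleophilic CH2 of 3 bonds to the ketene carbonyl carbon, so the ethoxy-bearing carbon ends up 1,3 to the ketone as required. Unsubstituted ketene is too unreactive, hence the chlorines and their removal by zinc. Two steps exchange a strained ring for an acyclic enol ether.

**C=CH2 and O–benzyl.** Enol ether 3 is the methylenation product of ester 2, and 2 is the benzyl ether of the commercial ester 1. Carbonyl methylenation with Cp2TiMe2 can only give the 1,1-disubstituted enol ether. An acid-catalysed ketal elimination route to the same compound could place the double bond on either side of the oxygenated carbon and would be one step longer.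

## Roads not taken

**Alternative 1:** C4 is cut from both neighbours (C3–C4 and C4–C5) and becomes the anion of silyl dithiane A1. C5–C6 with ring A comes from aryl oxirane A2, and C2–C3 with the ring B chain from alkyl oxirane A3. Forward, lithiated A1 opens A2 at its CH2 terminus. A polar phosphoramide co-solvent then triggers a 1,4-Brook rearrangement that moves silicon to the benzylic oxygen and regenerates a dithiane anion, which opens A3. Both bonds form in one flask to give the open-chain product A4.

- Merits: every operation is established, the union is convergent, and C4 arrives masked at the ketone level.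
- Weak points: no ring closes. A2 is an electron-rich styrene oxide, prone to rearrangement and to attack at the benzylic carbon. Closing the oxane afterwards means ionising the benzylic centre, so a stereocentre bought by resolution is destroyed and reset by the C2 carbinol. The dithiane must then be removed beside two electron-rich arenes.
- Comparison: with two oxiranes to prepare and at least four steps after the coupling, the route would run to roughly twelve steps. It is safer on precedent. The chosen plan sets against this about half the length, and a key step that closes the ring while setting the one controlled stereocentre.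

**Alternative 2:** the O1–C2 bond is cut with a vinyl group standing in for the C2 chain. Forward, [Ir(cod)Cl]2 (monovalent iridium) with a chiral BINOL-derived phosphoramidite ionises the open-chain allylic carbonate A5, and the benzylic C6 hydroxyl attacks the substituted allyl terminus to give vinyl oxane A6.

- Merits: the axial C4 oxygen is in place as a silyl ether before the ring forms, so no late ketone reduction and no enone hydrogenation are needed. Ring B is attached last, which would serve analogues. The reaction class has firm precedent.
- Weak points: A5 must already hold the C4 and C6 centres in the syn-1,3 relationship, so the sequence leading to it is long. The catalyst must match or override the substrate's bias, and the nucleophile is a hindered, ionisable benzylic alcohol. Hydroboration, cross-coupling and two deprotections follow.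
- Comparison: on the late-stage problems of the chosen plan (steps 6 and 7) this road is better. The chosen plan sets against it a much shorter sequence and only one stereocentre to control.

**Alternative 3:** O1–C6 and C2–C3 are cut. Forward, a chiral tridentate (Schiff base)CrCl catalyst (trivalent chromium) promotes an endo hetero-Diels–Alder reaction of the ring A silyloxydiene A7 with the ring B aldehyde A8 to give the cis silyl enol ether A9.

- Merits: this is known chemistry. It sets C2 and C6 together in one catalytic step and delivers the C4 ketone level directly. The step count is about the same as in the chosen plan.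
- Weak points: A8 is enolisable. A7 lacks a terminal alkoxy group and is therefore a sluggish, polymerisation-prone styryl diene. A9 holds a benzylic, allylic ether next to the electron-rich arene.
- Comparison: on precedent alone this road is the better one, and it is the benchmark. The chosen plan sets against it a non-enolisable aromatic aldehyde, an achiral strain-loaded partner that needs no activating group on a diene, and a single face to control. It would also give a general enantioselective entry to dihydropyranones from cyclobutanones if the key step works.

Key step: step 5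

Assumption: the ligand is whichever BINOL enantiomer directs the enolate to the Si face of aldehyde 8. The sense of induction has no precedent for this reaction.

Remark: compounds 1, 4 and 8 are catalogue chemicals. Ketone 6 is racemic at its ether carbon, and that centre disappears in step 4.

## Route

Step 1
Reactants: 1 ethyl 3-(4-hydroxy-3-methoxyphenyl)propanoate
Product: 2 ethyl 3-[4-(benzyloxy)-3-methoxyphenyl]propanoate
Conditions: BnBr, K2CO3, DMF, rt
Reagents that add atoms: benzyl bromide, BrCc1ccccc1
Why: Williamson ether synthesis on the phenoxide; the ester is inert to carbonate, and the benzyl ether survives every step up to the hydrogenation.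

Step 2
Reactants: 2 ethyl 3-[4-(benzyloxy)-3-methoxyphenyl]propanoate
Product: 3 1-(benzyloxy)-4-(3-ethoxybut-3-en-1-yl)-2-methoxybenzene
Conditions: Cp2TiMe2 (tetravalent titanium), toluene, 70 °C, dark; filtration through basic alumina
Reagents that add atoms: dimethyltitanocene Cp2TiMe2, [CH3-].[CH3-].[Ti+4].c1cc[cH-]c1.c1cc[cH-]c1
Why: Petasis olefination: thermally formed Cp2Ti=CH2 adds to the ester carbonyl and the oxatitanacyclobutane collapses to the enol ether. The reagent is not acidic, so the acid-labile product survives, and only the terminal enol ether can form.

Step 3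
Reactants: 3 1-(benzyloxy)-4-(3-ethoxybut-3-en-1-yl)-2-methoxybenzene; 4 trichloroacetyl chloride
Product: 6 rac-3-{2-[4-(benzyloxy)-3-methoxyphenyl]ethyl}-2,2-dichloro-3-ethoxycyclobutan-1-one, via dichloroketene 5 (not isolated)
Conditions: Zn–Cu couple, POCl3, Et2O, 0 °C → rt, slow addition of 4; crude product used directly
Reagents that add atoms: none
Why: Ketene–alkene [2+2] cycloaddition of dichloroketene with an enol ether, a standard route to 3-alkoxy-2,2-dichlorocyclobutanones. The nucleophilic CH2 of 3 bonds to the ketene carbonyl carbon, which places the ethoxy carbon 1,3 to the ketone; POCl3 ties up the zinc chloride that would otherwise attack enol ether or product.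

Step 4
Reactants: 6 rac-3-{2-[4-(benzyloxy)-3-methoxyphenyl]ethyl}-2,2-dichloro-3-ethoxycyclobutan-1-one
Product: 7 3-{2-[4-(benzyloxy)-3-methoxyphenyl]ethyl}-3-ethoxycyclobutan-1-one
Conditions: Zn dust, AcOH, TMEDA, EtOH, 0 °C → rt
Reagents that add atoms: none
Why: Reductive dechlorination through zinc enolates that are protonated in turn, as used for other 3-alkoxy-2,2-dichlorocyclobutanones. TMEDA buffers the acid and binds zinc salts, and ethanol as solvent makes any alkoxy exchange at the ether carbon degenerate; the product is achiral.

Step 5
Reactants: 7 3-{2-[4-(benzyloxy)-3-methoxyphenyl]ethyl}-3-ethoxycyclobutan-1-one; 8 4-(benzyloxy)-3-methoxybenzaldehyde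
Product: 11 (2S)-2-[4-(benzyloxy)-3-methoxyphenyl]-6-{2-[4-(benzyloxy)-3-methoxyphenyl]ethyl}-2,3-dihydro-4H-pyran-4-one, via enolate–oxocarbenium zwitterion 9 (not isolated), via 2-ethoxyoxan-4-one ketal 10 (not isolated)
Conditions: TiCl2(BINOLate) (1.1 equiv, the enantiomer that furnishes the (S) product, prepared beforehand; tetravalent titanium), 8 (1.5 equiv), 4 Å MS, CH2Cl2, −78 → −40 °C, slow addition of 7; then aq NaHCO3
Reagents that add atoms: none
Why: Proposed new method: the titanium centre binds the ketone oxygen of 7 and the strained bond between a ring CH2 and the ethoxy-bearing carbon breaks heterolytically, giving zwitterion 9, a titanium enolate tethered to a ketone-derived oxocarbenium ion. The enolate carbon adds to the aldehyde carbon of 8 (aldol, C5–C6), the new titanium alkoxide closes on the oxocarbenium carbon (O1–C2) in a 6-exo-trig mode to give ketal 10, and loss of ethanol toward the ketone leaves the vinylogous ester 11. The closest known reaction type is the BF3·OEt2-promoted formal [4+2] cycloaddition of 3-alkoxycyclobutanones with aldehydes, which gives racemic 2,3-dihydro-4-pyranones; control of the aldehyde face by a chiral Lewis acid is the unprecedented part. Because 9 is achiral, C6 can be set only by the BINOL-bound titanium, which carries the enolate and can hold the aldehyde as well, so that addition to the Si face of 8 through a closed six-membered transition state is expected to give the (S) centre. The step needs regioselective ring opening, which the mirror symmetry of 7 secures, since its two ring CH2 groups are equivalent and only one dipole can form. It also needs the aldol to outrun proton transfer within 9 and addition of 9 to a second molecule of 7, which an excess of the non-enolisable aldehyde and slow addition of 7 should favour. The tertiary donor carbon (ethoxy plus alkyl chain) stabilises the cation enough for this mild Lewis acid to open the ring at low temperature, which in turn spares the acid-labile benzylic C6–O1 bond of 11.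

Step 6
Reactants: 11 (2S)-2-[4-(benzyloxy)-3-methoxyphenyl]-6-{2-[4-(benzyloxy)-3-methoxyphenyl]ethyl}-2,3-dihydro-4H-pyran-4-one
Product: 12 (2S,6S)-2-(4-hydroxy-3-methoxyphenyl)-6-[2-(4-hydroxy-3-methoxyphenyl)ethyl]oxan-4-one
Conditions: H2 (1 atm), 10% Pd/C, EtOAc, rt
Reagents that add atoms: none
Why: Heterogeneous hydrogenation: syn addition of H2 to the C2=C3 enol ether double bond from the face opposite the C6 aryl group should give the cis-2,6 ketone, as is usual for 2,6-disubstituted dihydropyranones. Both benzyl aryl ethers are hydrogenolysed under the same conditions.

Step 7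
Reactants: 12 (2S,6S)-2-(4-hydroxy-3-methoxyphenyl)-6-[2-(4-hydroxy-3-methoxyphenyl)ethyl]oxan-4-one
Product: 13 (2S,4S,6S)-2-(4-hydroxy-3-methoxyphenyl)-6-[2-(4-hydroxy-3-methoxyphenyl)ethyl]oxan-4-ol
Conditions: LiBH(sec-Bu)3 (4 equiv), THF, −78 °C; then MeOH, aq NH4Cl
Reagents that add atoms: none
Why: Diastereoselective ketone reduction: the chair of 12 is locked by two equatorial substituents, so the bulky trialkylborohydride attacks from the equatorial side and should give the axial (4S) alcohol. Two equivalents are consumed in forming the lithium phenoxides, hence the excess.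

## Compound list

1 | ethyl 3-(4-hydroxy-3-methoxyphenyl)propanoate | CCOC(=O)CCc1ccc(O)c(OC)c1 | starting material
2 | ethyl 3-[4-(benzyloxy)-3-methoxyphenyl]propanoate | CCOC(=O)CCc1ccc(OCc2ccccc2)c(OC)c1 | intermediate
3 | 1-(benzyloxy)-4-(3-ethoxybut-3-en-1-yl)-2-methoxybenzene | C=C(OCC)CCc1ccc(OCc2ccccc2)c(OC)c1 | intermediate
4 | trichloroacetyl chloride | ClC(Cl)(Cl)C(Cl)=O | starting material
5 | dichloroketene | ClC(Cl)=C=O | intermediate (not isolated)
6 | rac-3-{2-[4-(benzyloxy)-3-methoxyphenyl]ethyl}-2,2-dichloro-3-ethoxycyclobutan-1-one | CCOC1(CCc2ccc(OCc3ccccc3)c(OC)c2)CC(=O)C1(Cl)Cl | intermediate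
7 | 3-{2-[4-(benzyloxy)-3-methoxyphenyl]ethyl}-3-ethoxycyclobutan-1-one | CCOC1(CCc2ccc(OCc3ccccc3)c(OC)c2)CC(=O)C1 | intermediate
8 | 4-(benzyloxy)-3-methoxybenzaldehyde | COc1cc(C=O)ccc1OCc1ccccc1 | starting material
9 | enolate–oxocarbenium zwitterion from 7, drawn without the titanium fragment on the enolate oxygen | CC[O+]=C(CCc1ccc(OCc2ccccc2)c(OC)c1)CC(=C)[O-] | intermediate (not isolated)
10 | (6S)-6-[4-(benzyloxy)-3-methoxyphenyl]-2-{2-[4-(benzyloxy)-3-methoxyphenyl]ethyl}-2-ethoxyoxan-4-one, either configuration at the ketal carbon | CCOC1(CCc2ccc(OCc3ccccc3)c(OC)c2)CC(=O)C[C@@H](c2ccc(OCc3ccccc3)c(OC)c2)O1 | intermediate (not isolated)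
11 | (2S)-2-[4-(benzyloxy)-3-methoxyphenyl]-6-{2-[4-(benzyloxy)-3-methoxyphenyl]ethyl}-2,3-dihydro-4H-pyran-4-one | COc1cc(CCC2=CC(=O)C[C@@H](c3ccc(OCc4ccccc4)c(OC)c3)O2)ccc1OCc1ccccc1 | intermediate
12 | (2S,6S)-2-(4-hydroxy-3-methoxyphenyl)-6-[2-(4-hydroxy-3-methoxyphenyl)ethyl]oxan-4-one | COc1cc(CC[C@H]2CC(=O)C[C@@H](c3ccc(O)c(OC)c3)O2)ccc1O | intermediate
13 | (2S,4S,6S)-2-(4-hydroxy-3-methoxyphenyl)-6-[2-(4-hydroxy-3-methoxyphenyl)ethyl]oxan-4-ol | COc1cc(CC[C@H]2C[C@H](O)C[C@@H](c3ccc(O)c(OC)c3)O2)ccc1O | target

## Step count and least certain steps

Total step count: 7. Longest linear sequence: 7 steps (1 → 13); compounds 4 and 8 are bought.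

**Step 5 (key step, the proposed new method).** The most likely failure is poor or unpredictable face selection, because the open zwitterion may react through an extended transition state outside the reach of the ligand. Two further processes threaten it: erosion of configuration afterwards by Lewis-acid ionisation of the benzylic C6–O1 bond, and proton transfer within the zwitterion that opens the ring without capturing the aldehyde.

The fallback uses known chemistry, sets out from ester 2 and aldehyde 8, and rejoins the route at 11. Claisen condensation of 2 with the sodium enolate of acetone (NaH, THF) should give 6-[4-(benzyloxy)-3-methoxyphenyl]hexane-2,4-dione F1. Double silylation (Me3SiCl/Et3N, then LiN(iPr)2/Me3SiCl, −78 °C) should give the 2,4-bis(trimethylsilyloxy)-1,3-diene F2. A vinylogous Mukaiyama aldol addition of F2 to 8, catalysed by Ti(OiPr)4/BINOL of the appropriate handedness (tetravalent titanium), should give the δ-hydroxy-β-diketone F3 after desilylation. Mild acid (CF3CO2H, CH2Cl2, 0 °C) should then close and dehydrate F3 to 11. The same two bonds are made, stepwise and without the strain-release step, at a cost of about two more operations.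

**Step 4.** The donor–acceptor four-membered ring may open under zinc halide and acetic acid, or the zinc enolate may expel ethoxide. Ketone 6 is the most labile compound of the route, which is why it is carried crude from step 3. The fallback goes from 6 to 7 by a neutral radical chain dechlorination (Bu3SnH, Et3B/air, toluene, rt), which replaces the metal enolate by an α-keto radical and keeps Lewis and protic acids out of the flask. It passes through no new compound (F0).

**Step 6.** Hydrogenolysis of the benzylic C6–O1 bond may compete with saturation of the trisubstituted enol ether double bond. In 11 this bond is a benzylic vinylogous ester, and it becomes more labile once the para phenol is free.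

The fallback sets out from 11, separates the three events, and rejoins the route at 13. Hydrogenation over Pd/C poisoned with ethylenediamine, which should spare benzyl ethers and benzylic C–O bonds, should give the bis-benzyl cis ketone F4. LiBH(sec-Bu)3 in THF at −78 °C should give the bis-benzyl axial alcohol F5. A short hydrogenolysis over Pd(OH)2/C in EtOAc, now with no vinylogous ester present, should give 13. This is one step more, and it also keeps free phenols out of the hydride reduction.

**Step 7.** Reduction may be incomplete or lose axial selectivity because the dilithium bis-phenoxide of 12 is poorly soluble in THF at −78 °C and the reaction has to be run warmer. Base-induced retro-oxa-Michael opening of the β-alkoxy ketone is a second possibility.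

The fallback sets out from 12 and rejoins the route at 13. Silylation of both phenols (t-BuMe2SiCl, imidazole, DMF) should give the bis-silyl ketone F6. LiBH(sec-Bu)3 at −78 °C should give the bis-silyl axial alcohol F7. Bu4NF buffered with AcOH should release 13.

## Further compounds

F1 | step 5 | 6-[4-(benzyloxy)-3-methoxyphenyl]hexane-2,4-dione | CC(=O)CC(=O)CCc1ccc(OCc2ccccc2)c(OC)c1
F2 | step 5 | (3Z)-6-[4-(benzyloxy)-3-methoxyphenyl]-2,4-bis(trimethylsilyloxy)hexa-1,3-diene | C=C(O[Si](C)(C)C)/C=C(/CCc1ccc(OCc2ccccc2)c(OC)c1)O[Si](C)(C)C
F3 | step 5 | (1S)-1,7-bis[4-(benzyloxy)-3-methoxyphenyl]-1-hydroxyheptane-3,5-dione | O=C(C[C@@H](c1ccc(OCc2ccccc2)c(OC)c1)O)CC(=O)CCc1ccc(OCc2ccccc2)c(OC)c1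
F0 | step 4 | none | none
F4 | step 6 | (2S,6S)-2-[4-(benzyloxy)-3-methoxyphenyl]-6-{2-[4-(benzyloxy)-3-methoxyphenyl]ethyl}oxan-4-one | COc1cc(CC[C@H]2CC(=O)C[C@@H](c3ccc(OCc4ccccc4)c(OC)c3)O2)ccc1OCc1ccccc1
F5 | step 6 | (2S,4S,6S)-2-[4-(benzyloxy)-3-methoxyphenyl]-6-{2-[4-(benzyloxy)-3-methoxyphenyl]ethyl}oxan-4-ol | COc1cc(CC[C@H]2C[C@H](O)C[C@@H](c3ccc(OCc4ccccc4)c(OC)c3)O2)ccc1OCc1ccccc1
F6 | step 7 | (2S,6S)-2-{4-[(tert-butyldimethylsilyl)oxy]-3-methoxyphenyl}-6-(2-{4-[(tert-butyldimethylsilyl)oxy]-3-methoxyphenyl}ethyl)oxan-4-one | COc1cc(CC[C@H]2CC(=O)C[C@@H](c3ccc(O[Si](C)(C)C(C)(C)C)c(OC)c3)O2)ccc1O[Si](C)(C)C(C)(C)C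
F7 | step 7 | (2S,4S,6S)-2-{4-[(tert-butyldimethylsilyl)oxy]-3-methoxyphenyl}-6-(2-{4-[(tert-butyldimethylsilyl)oxy]-3-methoxyphenyl}ethyl)oxan-4-ol | COc1cc(CC[C@H]2C[C@H](O)C[C@@H](c3ccc(O[Si](C)(C)C(C)(C)C)c(OC)c3)O2)ccc1O[Si](C)(C)C(C)(C)C
A1 | alternative 1 | 2-(tert-butyldimethylsilyl)-1,3-dithiane | CC(C)(C)[Si](C)(C)C1SCCCS1
A2 | alternative 1 | (R)-2-[4-(benzyloxy)-3-methoxyphenyl]oxirane | COc1cc([C@@H]2CO2)ccc1OCc1ccccc1
A3 | alternative 1 | (S)-2-{2-[4-(benzyloxy)-3-methoxyphenyl]ethyl}oxirane | COc1cc(CC[C@H]2CO2)ccc1OCc1ccccc1
A4 | alternative 1 | tert-butyl{(1S)-1-[4-(benzyloxy)-3-methoxyphenyl]-2-[2-{(2S)-4-[4-(benzyloxy)-3-methoxyphenyl]-2-hydroxybutyl}-1,3-dithian-2-yl]ethoxy}dimethylsilane | COc1cc(CC[C@H](O)CC2(C[C@@H](c3ccc(OCc4ccccc4)c(OC)c3)O[Si](C)(C)C(C)(C)C)SCCCS2)ccc1OCc1ccccc1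
A5 | alternative 2 | (2E,5S,7S)-7-[4-(benzyloxy)-3-methoxyphenyl]-5-[(tert-butyldimethylsilyl)oxy]-7-hydroxyhept-2-en-1-yl methyl carbonate | COC(=O)OC/C=C/C[C@H](O[Si](C)(C)C(C)(C)C)C[C@@H](c1ccc(OCc2ccccc2)c(OC)c1)O
A6 | alternative 2 | tert-butyl({(2S,4S,6R)-2-[4-(benzyloxy)-3-methoxyphenyl]-6-ethenyloxan-4-yl}oxy)dimethylsilane | C=C[C@H]1C[C@H](O[Si](C)(C)C(C)(C)C)C[C@@H](c2ccc(OCc3ccccc3)c(OC)c2)O1
A7 | alternative 3 | (E)-{[4-(4-(benzyloxy)-3-methoxyphenyl)buta-1,3-dien-2-yl]oxy}triethylsilane | C=C(O[Si](CC)(CC)CC)/C=C/c1ccc(OCc2ccccc2)c(OC)c1
A8 | alternative 3 | 3-[4-(benzyloxy)-3-methoxyphenyl]propanal | O=CCCc1ccc(OCc2ccccc2)c(OC)c1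
A9 | alternative 3 | triethyl{[(2S,6S)-6-[4-(benzyloxy)-3-methoxyphenyl]-2-{2-[4-(benzyloxy)-3-methoxyphenyl]ethyl}-3,6-dihydro-2H-pyran-4-yl]oxy}silane | COc1cc(CC[C@H]2CC(O[Si](CC)(CC)CC)=C[C@@H](c3ccc(OCc4ccccc4)c(OC)c3)O2)ccc1OCc1ccccc1
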